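**Retrosynthetic overview**
1. The strategy rests on two features: C7 is a carbinol carbon bonded to C1 of the guaiacyl ring, and the C8–C9 unit with its 8‑O‑4' aryl ether oxygen is a glycerate of known configuration.
2. Key disconnection C7–C1(guaiacyl): an aryl titanium reagent made from the aryl Grignard adds to the (S)‑2‑aryloxy‑3‑silyloxypropanal in the open Felkin (anti) mode, so C8 (S) sets C7 (R).
3. The C8–O(aryl) bond comes from Mitsunobu inversion of methyl (R)‑3‑O‑TBS‑glycerate with the O‑silylated syringyl alcohol; the ester is then reduced to the aldehyde.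
4. No ring is formed: both benzene rings are bought (syringaldehyde, 4‑bromo‑2‑methoxyphenol) and C8 comes from methyl (R)‑glycerate acetonide.
5. One fluoride step at the end removes the three TBS groups (guaiacyl O4, O9, syringyl benzylic O).

Key step: step 9

Remark on the chemistry: the guaiacyl phenol is carried as a TBS ether rather than a benzyl ether, so a single fluoride treatment frees all hydroxyls and no hydrogenolysis is run next to two benzylic alcohols. The Grignard reagent is prepared and titrated as a THF stock solution and counted as a compound of its own.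

**Step 1**
Reactants: 1 methyl (R)‑2,2‑dimethyl‑1,3‑dioxolane‑4‑carboxylate
Product: 2 methyl (R)‑2,3‑dihydroxypropanoate
Conditions: Dowex 50W‑X8 (H+), MeOH/H2O 9:1, rt; filter, concentrate
Reagents that add atoms: none
Why: acid‑catalysed acetonide (ketal) hydrolysis should free the diol without touching the methyl ester or the C2 stereocentre, and resin filtration avoids an aqueous work‑up of the water‑soluble product.

**Step 2**
Reactants: 2 methyl (R)‑2,3‑dihydroxypropanoate
Product: 3 methyl (R)‑3‑(tert‑butyldimethylsilyloxy)‑2‑hydroxypropanoate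
Conditions: TBSCl (1.05 equiv), imidazole, DMAP (cat.), CH2Cl2, 0 °C
Reagents that add atoms: tert‑butyldimethylsilyl chloride, CC(C)(C)[Si](C)(C)Cl
Why: regioselective silyl ether formation, in which the unhindered primary hydroxyl should react well before the secondary, electron‑poor α‑hydroxy ester OH.

**Step 3**
Reactants: 4 syringaldehyde
Product: 5 4‑(hydroxymethyl)‑2,6‑dimethoxyphenol (syringyl alcohol)
Conditions: NaBH4, MeOH, 0 °C → rt; aq NH4Cl to pH 7
Reagents that add atoms: none
Why: borohydride reduction of the aryl aldehyde, with a neutral work‑up so that the p‑hydroxybenzyl alcohol does not enter quinone‑methide chemistry.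

**Step 4**
Reactants: 5 4‑(hydroxymethyl)‑2,6‑dimethoxyphenol
Product: 6 4‑[(tert‑butyldimethylsilyloxy)methyl]‑2,6‑dimethoxyphenol
Conditions: TBSCl (1.05 equiv), imidazole, DMF, 0 °C
Reagents that add atoms: tert‑butyldimethylsilyl chloride, CC(C)(C)[Si](C)(C)Cl
Why: chemoselective silylation, since the primary benzylic alcohol should be silylated faster than the phenol that is flanked by, and hydrogen‑bonded to, two methoxy groups.

**Step 5**
Reactants: 3 methyl (R)‑3‑(tert‑butyldimethylsilyloxy)‑2‑hydroxypropanoate; 6 4‑[(tert‑butyldimethylsilyloxy)methyl]‑2,6‑dimethoxyphenol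
Product: 7 methyl (S)‑3‑(tert‑butyldimethylsilyloxy)‑2‑[4‑(tert‑butyldimethylsilyloxymethyl)‑2,6‑dimethoxyphenoxy]propanoate
Conditions: PPh3, DIAD, THF, 0 °C → rt
Reagents that add atoms: none
Why: Mitsunobu etherification, in which the phenoxide displaces the oxyphosphonium group at the carbonyl‑activated α‑carbon by SN2 and so inverts C2 from R to S (the later C8).

**Step 6**
Reactants: 7 methyl (S)‑3‑(tert‑butyldimethylsilyloxy)‑2‑[4‑(tert‑butyldimethylsilyloxymethyl)‑2,6‑dimethoxyphenoxy]propanoate
Product: 8 (S)‑3‑(tert‑butyldimethylsilyloxy)‑2‑[4‑(tert‑butyldimethylsilyloxymethyl)‑2,6‑dimethoxyphenoxy]propanal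
Conditions: DIBAL‑H (1.15 equiv), CH2Cl2, −78 °C; MeOH, then aq Rochelle salt; used crude at once, kept cold
Reagents that add atoms: none
Why: partial DIBAL reduction of an α‑alkoxy ester, whose chelated aluminium hemiacetal is stable at −78 °C and releases the aldehyde only on work‑up, so C8 is not touched.

**Step 7**
Reactants: 9 4‑bromo‑2‑methoxyphenol
Product: 10 (4‑bromo‑2‑methoxyphenoxy)(tert‑butyl)dimethylsilane
Conditions: TBSCl, imidazole, DMF, rt
Reagents that add atoms: tert‑butyldimethylsilyl chloride, CC(C)(C)[Si](C)(C)Cl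
Why: standard silyl ether formation on a phenol, which masks the acidic OH before the organometallic is made.

**Step 8**
Reactants: 10 (4‑bromo‑2‑methoxyphenoxy)(tert‑butyl)dimethylsilane
Product: 11 [4‑(tert‑butyldimethylsilyloxy)‑3‑methoxyphenyl]magnesium bromide (THF solution, titrated)
Conditions: Mg turnings, I2 (cat.), THF, rt → 45 °C
Reagents that add atoms: magnesium, [Mg]
Why: Grignard formation by insertion of magnesium into the aryl C–Br bond, to which the aryl silyl ether and the methyl ether are inert.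

**Step 9**
Reactants: 8 (S)‑3‑(tert‑butyldimethylsilyloxy)‑2‑[4‑(tert‑butyldimethylsilyloxymethyl)‑2,6‑dimethoxyphenoxy]propanal; 11 [4‑(tert‑butyldimethylsilyloxy)‑3‑methoxyphenyl]magnesium bromide
Product: 13 (1R,2S)‑3‑(tert‑butyldimethylsilyloxy)‑2‑[4‑(tert‑butyldimethylsilyloxymethyl)‑2,6‑dimethoxyphenoxy]‑1‑[4‑(tert‑butyldimethylsilyloxy)‑3‑methoxyphenyl]propan‑1‑ol, via aryltitanium triisopropoxide 12 (not isolated)
Conditions: 11 (1.5 equiv), ClTi(OiPr)3 (1.5 equiv), THF, −78 → −40 °C; then 8, THF, −78 → −20 °C; sat. aq NH4Cl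
Reagents that add atoms: none
Why: Transmetalation of 11 with ClTi(OiPr)3 gives the monoaryl titanium species 12, which adds 1,2 to the aldehyde carbon of 8 through an open transition state and so forms the C7–C1 bond and a C7 titanium alkoxide that is protonated on work‑up. The closest known reaction type is the non‑chelation‑controlled addition of organotitanium triisopropoxides to α‑alkoxy aldehydes under the polar Felkin–Anh model. No ring is closed. The new C7 stereocentre is controlled by C8: the C8–O(aryl) bond lies antiperiplanar to the incoming aryl group, C9 sits next to the carbonyl oxygen and the nucleophile passes the C8 hydrogen, which from the (S)‑aldehyde should give the 7R (anti, erythro) carbinol. The step needs anti addition over chelation‑controlled syn addition, and this should be secured by the bulky, weakly Lewis‑acidic Ti(OiPr)3 centre, which does not bridge the carbonyl oxygen to the hindered aryl ether oxygen between two methoxy groups or to the TBS‑shielded O9. The low basicity of 12 should also leave the enolisable C8–H and the β‑silyloxy group of 8 intact.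

**Step 10**
Reactants: 13 (1R,2S)‑3‑(tert‑butyldimethylsilyloxy)‑2‑[4‑(tert‑butyldimethylsilyloxymethyl)‑2,6‑dimethoxyphenoxy]‑1‑[4‑(tert‑butyldimethylsilyloxy)‑3‑methoxyphenyl]propan‑1‑ol
Product: 14 (1R,2S)‑1‑(4‑hydroxy‑3‑methoxyphenyl)‑2‑[4‑(hydroxymethyl)‑2,6‑dimethoxyphenoxy]propane‑1,3‑diol (target)
Conditions: TBAF (4 equiv), AcOH (4 equiv), THF, 0 °C → rt
Reagents that add atoms: none
Why: fluoride‑mediated desilylation should cleave the two alkyl TBS ethers and the aryl TBS ether in one operation, and the acetic acid buffer keeps the phenoxide and the benzylic carbinols from base‑induced side reactions, so neither stereocentre is touched.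

**Compound list**
1 | methyl (R)‑2,2‑dimethyl‑1,3‑dioxolane‑4‑carboxylate | COC(=O)[C@H]1COC(C)(C)O1 | starting material
2 | methyl (R)‑2,3‑dihydroxypropanoate | COC(=O)[C@H](O)CO | intermediate
3 | methyl (R)‑3‑(tert‑butyldimethylsilyloxy)‑2‑hydroxypropanoate | COC(=O)[C@H](O)CO[Si](C)(C)C(C)(C)C | intermediate
4 | syringaldehyde | COc1cc(C=O)cc(OC)c1O | starting material
5 | 4‑(hydroxymethyl)‑2,6‑dimethoxyphenol | COc1cc(CO)cc(OC)c1O | intermediate
6 | 4‑[(tert‑butyldimethylsilyloxy)methyl]‑2,6‑dimethoxyphenol | COc1cc(CO[Si](C)(C)C(C)(C)C)cc(OC)c1O | intermediate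
7 | methyl (S)‑3‑(tert‑butyldimethylsilyloxy)‑2‑[4‑(tert‑butyldimethylsilyloxymethyl)‑2,6‑dimethoxyphenoxy]propanoate | COC(=O)[C@H](CO[Si](C)(C)C(C)(C)C)Oc1c(OC)cc(CO[Si](C)(C)C(C)(C)C)cc1OC | intermediate
8 | (S)‑3‑(tert‑butyldimethylsilyloxy)‑2‑[4‑(tert‑butyldimethylsilyloxymethyl)‑2,6‑dimethoxyphenoxy]propanal | O=C[C@H](CO[Si](C)(C)C(C)(C)C)Oc1c(OC)cc(CO[Si](C)(C)C(C)(C)C)cc1OC | intermediate
9 | 4‑bromo‑2‑methoxyphenol | COc1cc(Br)ccc1O | starting material
10 | (4‑bromo‑2‑methoxyphenoxy)(tert‑butyl)dimethylsilane | COc1cc(Br)ccc1O[Si](C)(C)C(C)(C)C | intermediate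
11 | [4‑(tert‑butyldimethylsilyloxy)‑3‑methoxyphenyl]magnesium bromide | COc1cc([Mg]Br)ccc1O[Si](C)(C)C(C)(C)C | intermediate
12 | [4‑(tert‑butyldimethylsilyloxy)‑3‑methoxyphenyl]titanium triisopropoxide | COc1cc([Ti](OC(C)C)(OC(C)C)OC(C)C)ccc1O[Si](C)(C)C(C)(C)C | intermediate
13 | (1R,2S)‑3‑(tert‑butyldimethylsilyloxy)‑2‑[4‑(tert‑butyldimethylsilyloxymethyl)‑2,6‑dimethoxyphenoxy]‑1‑[4‑(tert‑butyldimethylsilyloxy)‑3‑methoxyphenyl]propan‑1‑ol | COc1cc([C@@H](O)[C@H](CO[Si](C)(C)C(C)(C)C)Oc2c(OC)cc(CO[Si](C)(C)C(C)(C)C)cc2OC)ccc1O[Si](C)(C)C(C)(C)C | intermediate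
14 | (1R,2S)‑1‑(4‑hydroxy‑3‑methoxyphenyl)‑2‑[4‑(hydroxymethyl)‑2,6‑dimethoxyphenoxy]propane‑1,3‑diol | COc1cc([C@@H](O)[C@H](CO)Oc2c(OC)cc(CO)cc2OC)ccc1O | target

**Step count**
Total: 10 steps. Longest linear sequence: 6 steps (steps 1, 2, 5, 6, 9, 10).

**Steps most likely to fail**

Step 9 (key addition). Syn delivery of the aryl group through a metal bridge between the carbonyl and an ether oxygen may compete with the open Felkin mode. The aldehyde may also enolise or lose silanolate before it is attacked, which would erode C8. The fallback sets out from ester 7 and avoids the aldehyde. Ester 7 is converted with MeNHOMe·HCl and i‑PrMgCl (THF, −20 °C) into the Weinreb amide (S)‑3‑(tert‑butyldimethylsilyloxy)‑2‑[4‑(tert‑butyldimethylsilyloxymethyl)‑2,6‑dimethoxyphenoxy]‑N‑methoxy‑N‑methylpropanamide F1. Grignard reagent 11 (THF, 0 °C) then gives the aryl ketone (S)‑3‑(tert‑butyldimethylsilyloxy)‑2‑[4‑(tert‑butyldimethylsilyloxymethyl)‑2,6‑dimethoxyphenoxy]‑1‑[4‑(tert‑butyldimethylsilyloxy)‑3‑methoxyphenyl]propan‑1‑one F2. The ketone is reduced with Zn(BH4)2 (Et2O, −30 °C) under chelation control: hydride should attack the zinc‑bridged C=O/O‑aryl chelate from the face of the C8 hydrogen and give the anti (7R,8S) alcohol. The fallback rejoins the route at 13.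

Step 5 (Mitsunobu). The doubly ortho‑substituted phenol may attack the oxyphosphonium intermediate too slowly, so that alkylation of the reduced azodicarboxylate or elimination takes over. The fallback sets out from alcohol 3 and uses a sulfonate displacement. Alcohol 3 is converted with Tf2O and 2,6‑lutidine (CH2Cl2, −78 °C) into methyl (R)‑3‑(tert‑butyldimethylsilyloxy)‑2‑(trifluoromethylsulfonyloxy)propanoate F3. Phenol 6 with K2CO3 (MeCN, −20 → 0 °C) should displace the triflate by SN2 with the same inversion. The fallback rejoins the route at 7.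

Step 6 (partial reduction). Collapse of the aluminium hemiacetal before quench may lead to over‑reduction, or the α‑aryloxy aldehyde may epimerise during a slow work‑up. The fallback sets out from ester 7 and goes through the alcohol oxidation state. Ester 7 is reduced fully with DIBAL‑H (2.5 equiv, CH2Cl2, −78 → 0 °C) to (R)‑3‑(tert‑butyldimethylsilyloxy)‑2‑[4‑(tert‑butyldimethylsilyloxymethyl)‑2,6‑dimethoxyphenoxy]propan‑1‑ol F4. This alcohol is worked up cold at neutral pH, because silyl migration between its two primary oxygens would erode the enantiomeric purity. It is oxidised with Dess–Martin periodinane and NaHCO3 (CH2Cl2, 0 °C) just before use. The fallback rejoins the route at 8.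

**Further compounds**
F1 | step 9 | (S)‑3‑(tert‑butyldimethylsilyloxy)‑2‑[4‑(tert‑butyldimethylsilyloxymethyl)‑2,6‑dimethoxyphenoxy]‑N‑methoxy‑N‑methylpropanamide | CON(C)C(=O)[C@H](CO[Si](C)(C)C(C)(C)C)Oc1c(OC)cc(CO[Si](C)(C)C(C)(C)C)cc1OC
F2 | step 9 | (S)‑3‑(tert‑butyldimethylsilyloxy)‑2‑[4‑(tert‑butyldimethylsilyloxymethyl)‑2,6‑dimethoxyphenoxy]‑1‑[4‑(tert‑butyldimethylsilyloxy)‑3‑methoxyphenyl]propan‑1‑one | COc1cc(C(=O)[C@H](CO[Si](C)(C)C(C)(C)C)Oc2c(OC)cc(CO[Si](C)(C)C(C)(C)C)cc2OC)ccc1O[Si](C)(C)C(C)(C)C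
F3 | step 5 | methyl (R)‑3‑(tert‑butyldimethylsilyloxy)‑2‑(trifluoromethylsulfonyloxy)propanoate | COC(=O)[C@H](OS(=O)(=O)C(F)(F)F)CO[Si](C)(C)C(C)(C)C
F4 | step 6 | (R)‑3‑(tert‑butyldimethylsilyloxy)‑2‑[4‑(tert‑butyldimethylsilyloxymethyl)‑2,6‑dimethoxyphenoxy]propan‑1‑ol | OC[C@H](CO[Si](C)(C)C(C)(C)C)Oc1c(OC)cc(CO[Si](C)(C)C(C)(C)C)cc1OC
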